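**Retrosynthetic overview**
- The route rests on the lactone carbonyl C9' of ring C (the butyrolactone). It lies between the ring oxygen on C9 and the alpha carbon C8', which carries the ring B benzylic carbon C7', so it is inserted last as CO between the C9 hydroxyl and an aryl alkyne C8'≡C7'. Ring C is the only ring formed; rings A and B are bought as arenes.
- After ring closure: conjugate reduction of the C7'=C8' benzylidene, equilibration of C8' to the trans lactone, hydrogenolysis of three benzyl ethers.
- The alkynol comes from Sonogashira coupling (C7'–aryl bond) of a terminal alkyne carrying the C8 stereocentre with the ring B iodide, then desilylation.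
- The terminal alkyne comes from aldehyde homologation. C8 is set by auxiliary-controlled hydroxymethylation of the O-benzyl dihydroferulic acid imide (the acid carbon becomes C8', formaldehyde supplies C9).
- The ring B iodide comes from o-vanillin by para-iodination, Dakin oxidation and benzylation.

Key step: step 13

Remarks on the chemistry:
- Lignan numbering is used: C7–C9 on the ring A arm, C7'–C9' on the ring B arm.
- Electrophilic iodination of a 3-methoxycatechol ether would go ortho/para to an outer oxygen, not to the carbon para to the central oxygen. Ring B is therefore taken from o-vanillin, in which phenol and aldehyde both direct iodine to the required carbon.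
- The descriptor at C8 alternates (S in 7 and 8, R in 9, S in 10, R from 11 on) only because substituent priorities change. No bond to C8 is made or broken after step 3.
- Dihydroferulic acid, o-vanillin and (R)-4-benzyloxazolidin-2-one are assumed to be commercial.

**Route**

Step 1
Reactants: 1 dihydroferulic acid
Product: 3 3-(4-benzyloxy-3-methoxyphenyl)propanoic acid, via benzyl ester 2 (not isolated)
Conditions: BnBr (2.2 equiv), K2CO3, DMF, 60 °C; then aq NaOH, MeOH, 60 °C; HCl
Reagents that add atoms: benzyl bromide BrCc1ccccc1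
Why: Williamson benzylation of phenoxide and carboxylate followed by saponification of the benzyl ester in the same pot leaves only the phenol protected, as a benzyl ether that lasts until the final hydrogenolysis.

Step 2
Reactants: 3 3-(4-benzyloxy-3-methoxyphenyl)propanoic acid; 4 (R)-4-benzyloxazolidin-2-one
Product: 6 (R)-4-benzyl-3-[3-(4-benzyloxy-3-methoxyphenyl)propanoyl]oxazolidin-2-one, via pivalic mixed anhydride 5 (not isolated)
Conditions: PivCl, Et3N, THF, −20 °C; then LiCl, 4, −20 °C to rt
Reagents that add atoms: pivaloyl chloride CC(C)(C)C(Cl)=O (its acyl group is carried by 5 only and leaves again as pivalate)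
Why: N-acylation of the oxazolidinone through the mixed pivalic anhydride with LiCl/Et3N activation is the standard mild loading of this auxiliary, attack taking place at the unhindered acyl carbon of the anhydride.

Step 3
Reactants: 6 (R)-4-benzyl-3-[3-(4-benzyloxy-3-methoxyphenyl)propanoyl]oxazolidin-2-one
Product: 7 (R)-4-benzyl-3-[(S)-2-(4-benzyloxy-3-methoxybenzyl)-3-hydroxypropanoyl]oxazolidin-2-one
Conditions: TiCl4 (1.05 equiv), i-Pr2NEt, CH2Cl2, 0 °C; then 1,3,5-trioxane, TiCl4 (1.05 equiv), 0 °C; aq NH4Cl
Reagents that add atoms: 1,3,5-trioxane C1OCOCO1 (delivers one formaldehyde unit)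
Why: In this Evans-type hydroxymethylation the chelated Z titanium enolate is attacked by TiCl4-activated formaldehyde on the face opposite the C4 benzyl group of the (R)-auxiliary, which sets C8 (S in 7, the sense that becomes R in the alkynol) and supplies C9.

Step 4
Reactants: 7 (R)-4-benzyl-3-[(S)-2-(4-benzyloxy-3-methoxybenzyl)-3-hydroxypropanoyl]oxazolidin-2-one
Product: 8 (R)-4-benzyl-3-[(S)-2-(4-benzyloxy-3-methoxybenzyl)-3-(tert-butyldimethylsilyloxy)propanoyl]oxazolidin-2-one
Conditions: TBSCl, imidazole, DMF, rt
Reagents that add atoms: tert-butyldimethylsilyl chloride CC(C)(C)[Si](C)(C)Cl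
Why: Standard silylation of the primary alcohol marks the C9 oxygen, keeps the two arms on C8 different after the auxiliary is removed, and blocks retro-aldol cleavage.

Step 5
Reactants: 8 (R)-4-benzyl-3-[(S)-2-(4-benzyloxy-3-methoxybenzyl)-3-(tert-butyldimethylsilyloxy)propanoyl]oxazolidin-2-one
Product: 9 (R)-2-(4-benzyloxy-3-methoxybenzyl)-3-(tert-butyldimethylsilyloxy)propan-1-ol
Conditions: LiBH4, MeOH (1 equiv), THF, 0 °C
Reagents that add atoms: none
Why: LiBH4 reductively cleaves the exocyclic imide carbonyl to the primary alcohol and releases the auxiliary without touching silyl or benzyl ethers, and at 0 °C no silyl migration between the two oxygens (which would racemise C8) is expected.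

Step 6
Reactants: 9 (R)-2-(4-benzyloxy-3-methoxybenzyl)-3-(tert-butyldimethylsilyloxy)propan-1-ol
Product: 10 (S)-2-(4-benzyloxy-3-methoxybenzyl)-3-(tert-butyldimethylsilyloxy)propanal
Conditions: TEMPO (10 mol %), PhI(OAc)2, CH2Cl2, rt
Reagents that add atoms: none
Why: The oxoammonium (TEMPO) oxidation stops at the aldehyde under nearly neutral conditions, so the alpha stereocentre C8 should not epimerise.

Step 7
Reactants: 10 (S)-2-(4-benzyloxy-3-methoxybenzyl)-3-(tert-butyldimethylsilyloxy)propanal
Product: 11 (R)-tert-butyl{[2-(4-benzyloxy-3-methoxybenzyl)but-3-yn-1-yl]oxy}dimethylsilane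
Conditions: dimethyl (1-diazo-2-oxopropyl)phosphonate, K2CO3, MeOH, 0 °C to rt
Reagents that add atoms: dimethyl (1-diazo-2-oxopropyl)phosphonate COP(=O)(OC)C(=[N+]=[N-])C(C)=O
Why: In the Ohira–Bestmann variant of the Seyferth–Gilbert homologation the diazomethylphosphonate anion made in situ adds to the aldehyde, and loss of phosphate and N2 with a 1,2-hydride shift gives the terminal alkyne (inner carbon C8', new carbon C7') under carbonate conditions mild enough for an alpha-branched beta-silyloxy aldehyde.

Step 8
Reactants: 12 o-vanillin (2-hydroxy-3-methoxybenzaldehyde)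
Product: 13 2-hydroxy-5-iodo-3-methoxybenzaldehyde
Conditions: ICl, AcOH, rt
Reagents that add atoms: iodine monochloride ClI
Why: In this electrophilic aromatic iodination the free phenol directs para and the aldehyde meta, both to C5, the carbon that ends para to the central oxygen of ring B.

Step 9
Reactants: 13 2-hydroxy-5-iodo-3-methoxybenzaldehyde
Product: 15 5-iodo-3-methoxybenzene-1,2-diol, via aryl formate 14 (not isolated)
Conditions: 30% aq H2O2, NaOH, H2O/THF, 0 °C to rt, N2; then HCl
Reagents that add atoms: hydrogen peroxide OO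
Why: In the Dakin oxidation hydroperoxide adds to the ortho-hydroxy aldehyde, aryl migration gives the formate 14, and its hydrolysis in the alkaline medium unveils the catechol with the aryl iodide untouched.

Step 10
Reactants: 15 5-iodo-3-methoxybenzene-1,2-diol
Product: 16 1,2-bis(benzyloxy)-5-iodo-3-methoxybenzene
Conditions: BnBr (2.5 equiv), K2CO3, DMF, rt, N2
Reagents that add atoms: benzyl bromide BrCc1ccccc1
Why: Double Williamson benzylation puts the same protecting group on ring B as on ring A, so that one hydrogenolysis frees all three phenols at the end.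

Step 11
Reactants: 11 (R)-tert-butyl{[2-(4-benzyloxy-3-methoxybenzyl)but-3-yn-1-yl]oxy}dimethylsilane; 16 1,2-bis(benzyloxy)-5-iodo-3-methoxybenzene
Product: 17 (R)-tert-butyl{[2-(4-benzyloxy-3-methoxybenzyl)-4-(3,4-bis(benzyloxy)-5-methoxyphenyl)but-3-yn-1-yl]oxy}dimethylsilane
Conditions: PdCl2(PPh3)2 (3 mol %), CuI (5 mol %), Et3N/THF, rt, degassed
Reagents that add atoms: none
Why: In the Sonogashira coupling, oxidative addition of the aryl iodide to zerovalent palladium formed in situ, transmetalation of the copper acetylide of 11 and reductive elimination form the C7'–aryl bond at room temperature without touching C8.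

Step 12
Reactants: 17 (R)-tert-butyl{[2-(4-benzyloxy-3-methoxybenzyl)-4-(3,4-bis(benzyloxy)-5-methoxyphenyl)but-3-yn-1-yl]oxy}dimethylsilane
Product: 18 (R)-2-(4-benzyloxy-3-methoxybenzyl)-4-[3,4-bis(benzyloxy)-5-methoxyphenyl]but-3-yn-1-ol
Conditions: TBAF, THF, 0 °C to rt
Reagents that add atoms: none
Why: Fluoride cleaves the primary silyl ether and frees the C9 hydroxyl needed as the nucleophile of the carbonylation, aryl benzyl ethers and the alkyne being inert to TBAF.

Step 13
Reactants: 18 (R)-2-(4-benzyloxy-3-methoxybenzyl)-4-[3,4-bis(benzyloxy)-5-methoxyphenyl]but-3-yn-1-ol; 19 carbon monoxide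
Product: 20 (3E,4R)-4-(4-benzyloxy-3-methoxybenzyl)-3-[3,4-bis(benzyloxy)-5-methoxybenzylidene]dihydrofuran-2(3H)-one
Conditions: PdCl2(PPh3)2 (5 mol %), SnCl2 (5 mol %), CO (7 atm), MeCN (THF cosolvent if needed), 75 °C
Reagents that add atoms: none
Why: Under CO, PdCl2(PPh3)2 with SnCl2 takes up the C9 hydroxyl of 18 as an alkoxycarbonyl ligand on divalent palladium (loss of HCl), the tethered alkyne inserts syn into the palladium–acyl bond so that C9' bonds to C8' and palladium sits on the aryl-bearing C7', and the liberated HCl cleaves the alkenyl–palladium bond with retention to return the divalent palladium chloride. The closest known reaction type is the palladium-catalysed cyclocarbonylation of homopropargylic alcohols to alpha-methylene and (E)-alpha-alkylidene gamma-butyrolactones. Ring C closes in a 5-exo-dig mode through the O–C9' and C9'–C8' bonds, and the two-carbon tether C9–C8 rules out another ring size or the reverse regiochemistry of insertion. No stereocentre is created, and C8, which the metal does not touch, keeps its R configuration. The E geometry follows from syn addition and retentive protonolysis, which leave the C7' hydrogen cis to the carbonyl. The step needs chemoselectivity for the alkoxycarbonyl pathway over direct attack of the hydroxyl on the palladium-activated alkyne, which CO pressure and the phosphine/trichlorostannyl ligand set are expected to secure, while the aryl group stabilises palladium at C7' during insertion.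

Step 14
Reactants: 20 (3E,4R)-4-(4-benzyloxy-3-methoxybenzyl)-3-[3,4-bis(benzyloxy)-5-methoxybenzylidene]dihydrofuran-2(3H)-one
Product: 22 (3R,4R)-3-[3,4-bis(benzyloxy)-5-methoxybenzyl]-4-(4-benzyloxy-3-methoxybenzyl)dihydrofuran-2(3H)-one, via cis-lactone 21 (not isolated)
Conditions: NaBH4, NiCl2·6H2O (cat.), MeOH/THF, 0 °C; filter, evaporate; then DBU, PhMe, 80 °C
Reagents that add atoms: none
Why: Nickel boride (Ni2B) formed from NiCl2 and NaBH4 effects conjugate reduction of the benzylidene lactone with hydrogen delivered to C8' mainly on the face away from the C8 substituent (chiefly the cis lactone 21, some trans), and DBU, added only once the alkene is gone so that it cannot shift into the ring, equilibrates C8' through the lactone enolate to the thermodynamically preferred trans lactone while the non-acidic C8 stays fixed.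

Step 15
Reactants: 22 (3R,4R)-3-[3,4-bis(benzyloxy)-5-methoxybenzyl]-4-(4-benzyloxy-3-methoxybenzyl)dihydrofuran-2(3H)-one
Product: 23 (−)-thujaplicatin, (3R,4R)-3-(3,4-dihydroxy-5-methoxybenzyl)-4-(4-hydroxy-3-methoxybenzyl)dihydrofuran-2(3H)-one
Conditions: H2 (1 atm), 10% Pd/C, EtOAc/MeOH, rt
Reagents that add atoms: none
Why: Hydrogenolysis of the three aryl benzyl ethers over Pd/C under neutral conditions leaves the lactone, the methyl ethers and both stereocentres untouched and gives the target.

**Compound list**

1 | dihydroferulic acid, 3-(4-hydroxy-3-methoxyphenyl)propanoic acid | COc1cc(CCC(=O)O)ccc1O | starting material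
2 | benzyl 3-(4-benzyloxy-3-methoxyphenyl)propanoate | COc1cc(CCC(=O)OCc2ccccc2)ccc1OCc1ccccc1 | intermediate
3 | 3-(4-benzyloxy-3-methoxyphenyl)propanoic acid | COc1cc(CCC(=O)O)ccc1OCc1ccccc1 | intermediate
4 | (R)-4-benzyloxazolidin-2-one | O=C1OC[C@@H](Cc2ccccc2)N1 | starting material
5 | 3-(4-benzyloxy-3-methoxyphenyl)propanoic pivalic anhydride | COc1cc(CCC(=O)OC(=O)C(C)(C)C)ccc1OCc1ccccc1 | intermediate
6 | (R)-4-benzyl-3-[3-(4-benzyloxy-3-methoxyphenyl)propanoyl]oxazolidin-2-one | O=C1OC[C@@H](Cc2ccccc2)N1C(=O)CCc1ccc(OCc2ccccc2)c(OC)c1 | intermediate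
7 | (R)-4-benzyl-3-[(S)-2-(4-benzyloxy-3-methoxybenzyl)-3-hydroxypropanoyl]oxazolidin-2-one | O=C1OC[C@@H](Cc2ccccc2)N1C(=O)[C@H](CO)Cc1ccc(OCc2ccccc2)c(OC)c1 | intermediate
8 | (R)-4-benzyl-3-[(S)-2-(4-benzyloxy-3-methoxybenzyl)-3-(tert-butyldimethylsilyloxy)propanoyl]oxazolidin-2-one | O=C1OC[C@@H](Cc2ccccc2)N1C(=O)[C@H](CO[Si](C)(C)C(C)(C)C)Cc1ccc(OCc2ccccc2)c(OC)c1 | intermediate
9 | (R)-2-(4-benzyloxy-3-methoxybenzyl)-3-(tert-butyldimethylsilyloxy)propan-1-ol | OC[C@H](CO[Si](C)(C)C(C)(C)C)Cc1ccc(OCc2ccccc2)c(OC)c1 | intermediate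
10 | (S)-2-(4-benzyloxy-3-methoxybenzyl)-3-(tert-butyldimethylsilyloxy)propanal | O=C[C@H](CO[Si](C)(C)C(C)(C)C)Cc1ccc(OCc2ccccc2)c(OC)c1 | intermediate
11 | (R)-tert-butyl{[2-(4-benzyloxy-3-methoxybenzyl)but-3-yn-1-yl]oxy}dimethylsilane | C#C[C@H](CO[Si](C)(C)C(C)(C)C)Cc1ccc(OCc2ccccc2)c(OC)c1 | intermediate
12 | o-vanillin, 2-hydroxy-3-methoxybenzaldehyde | COc1cccc(C=O)c1O | starting material
13 | 2-hydroxy-5-iodo-3-methoxybenzaldehyde | COc1cc(I)cc(C=O)c1O | intermediate
14 | 2-hydroxy-5-iodo-3-methoxyphenyl formate | COc1cc(I)cc(OC=O)c1O | intermediate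
15 | 5-iodo-3-methoxybenzene-1,2-diol | COc1cc(I)cc(O)c1O | intermediate
16 | 1,2-bis(benzyloxy)-5-iodo-3-methoxybenzene | COc1cc(I)cc(OCc2ccccc2)c1OCc1ccccc1 | intermediate
17 | (R)-tert-butyl{[2-(4-benzyloxy-3-methoxybenzyl)-4-(3,4-bis(benzyloxy)-5-methoxyphenyl)but-3-yn-1-yl]oxy}dimethylsilane | COc1cc(C[C@@H](CO[Si](C)(C)C(C)(C)C)C#Cc2cc(OCc3ccccc3)c(OCc3ccccc3)c(OC)c2)ccc1OCc1ccccc1 | intermediate
18 | (R)-2-(4-benzyloxy-3-methoxybenzyl)-4-[3,4-bis(benzyloxy)-5-methoxyphenyl]but-3-yn-1-ol | COc1cc(C[C@@H](CO)C#Cc2cc(OCc3ccccc3)c(OCc3ccccc3)c(OC)c2)ccc1OCc1ccccc1 | intermediate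
19 | carbon monoxide | [C-]#[O+] | starting material
20 | (3E,4R)-4-(4-benzyloxy-3-methoxybenzyl)-3-[3,4-bis(benzyloxy)-5-methoxybenzylidene]dihydrofuran-2(3H)-one | COc1cc(C[C@H]2COC(=O)/C2=C/c2cc(OCc3ccccc3)c(OCc3ccccc3)c(OC)c2)ccc1OCc1ccccc1 | intermediate
21 | (3S,4R)-3-[3,4-bis(benzyloxy)-5-methoxybenzyl]-4-(4-benzyloxy-3-methoxybenzyl)dihydrofuran-2(3H)-one (cis) | COc1cc(C[C@H]2COC(=O)[C@H]2Cc2cc(OCc3ccccc3)c(OCc3ccccc3)c(OC)c2)ccc1OCc1ccccc1 | intermediate
22 | (3R,4R)-3-[3,4-bis(benzyloxy)-5-methoxybenzyl]-4-(4-benzyloxy-3-methoxybenzyl)dihydrofuran-2(3H)-one (trans) | COc1cc(C[C@H]2COC(=O)[C@@H]2Cc2cc(OCc3ccccc3)c(OCc3ccccc3)c(OC)c2)ccc1OCc1ccccc1 | intermediate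
23 | (−)-thujaplicatin, (3R,4R)-3-(3,4-dihydroxy-5-methoxybenzyl)-4-(4-hydroxy-3-methoxybenzyl)dihydrofuran-2(3H)-one | COc1cc(C[C@H]2COC(=O)[C@@H]2Cc2cc(O)c(O)c(OC)c2)ccc1O | target

**Step count and risks**

Total: 15 steps. Longest linear sequence: 12 steps (steps 1–7 and 11–15, from dihydroferulic acid 1); steps 8–10 make the ring B iodide.

Steps most likely to fail:

1. Step 13 (cyclocarbonylation). The free hydroxyl may add directly to the palladium-activated alkyne (cycloisomerisation to a dihydrofuran) faster than it is carbonylated. Insertion of the internal aryl alkyne may be so slow that the catalyst is reduced to palladium metal. Prolonged heating may move the exocyclic double bond into the ring and so erase C8. The fallback sets out from alkynol 18 and closes the same two bonds by a radical path. Phosgene (solution in toluene) with pyridine in CH2Cl2 at 0 °C should give the chloroformate F1, and benzeneselenol with pyridine should convert it into the Se-phenyl selenocarbonate F2. Slow addition of Bu3SnH with AIBN in benzene at 80 °C should generate the alkoxycarbonyl radical, which cyclises 5-exo-dig onto C8'; the aryl-stabilised vinyl radical at C7' then abstracts hydrogen. This should give lactone 20 together with its Z isomer F3. The mixture enters step 14 unchanged, since the geometry at C7' is lost there, so the fallback comes back at 20.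

2. Step 3 (hydroxymethylation). TiCl4 may cleave the aryl benzyl ether through chelation by the two ring A oxygens. The adduct may take up a second formaldehyde or revert by retro-aldol reaction on work-up. Incomplete enolisation may erode the facial selectivity. The fallback sets out from acid 3 and sets C8 by enamine catalysis in place of the auxiliary. BH3·SMe2 in THF should reduce 3 to 3-(4-benzyloxy-3-methoxyphenyl)propan-1-ol F4, and TEMPO/PhI(OAc)2 should oxidise it to 3-(4-benzyloxy-3-methoxyphenyl)propanal F5. Aqueous formaldehyde with catalytic (R)-α,α-diphenylprolinol trimethylsilyl ether in toluene/pH 7 phosphate buffer should give (S)-2-(4-benzyloxy-3-methoxybenzyl)-3-hydroxypropanal F6; the bulky group of the catalyst shields one face of the E enamine. The crude hydroxy aldehyde is silylated at once with TBSCl/imidazole and comes back to the route at aldehyde 10, bypassing steps 2–6. The enantiomeric purity would have to be checked at 10 before going on.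

3. Step 7 (alkyne homologation). The carbonate/methanol medium may epimerise C8 of aldehyde 10 through its enolate, or expel the silyloxy group by beta-elimination, before the homologation is complete. Either would lower the enantiomeric purity of everything downstream. The fallback sets out from aldehyde 10 and uses the Corey–Fuchs sequence. CBr4/PPh3 with Et3N in CH2Cl2 at 0 °C should give the dibromoalkene (R)-tert-butyl{[2-(4-benzyloxy-3-methoxybenzyl)-4,4-dibromobut-3-en-1-yl]oxy}dimethylsilane F7 under non-enolising conditions. n-BuLi (2.1 equiv) in THF at −78 °C followed by NH4Cl should then give the terminal alkyne by bromine–lithium exchange and rearrangement. The fallback comes back at alkyne 11.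

Further compounds
F1 | step 13 | (R)-2-(4-benzyloxy-3-methoxybenzyl)-4-[3,4-bis(benzyloxy)-5-methoxyphenyl]but-3-yn-1-yl carbonochloridate | COc1cc(C[C@@H](COC(Cl)=O)C#Cc2cc(OCc3ccccc3)c(OCc3ccccc3)c(OC)c2)ccc1OCc1ccccc1
F2 | step 13 | O-{(R)-2-(4-benzyloxy-3-methoxybenzyl)-4-[3,4-bis(benzyloxy)-5-methoxyphenyl]but-3-yn-1-yl} Se-phenyl selenocarbonate | COc1cc(C[C@@H](COC(=O)[Se]c2ccccc2)C#Cc2cc(OCc3ccccc3)c(OCc3ccccc3)c(OC)c2)ccc1OCc1ccccc1
F3 | step 13 | (3Z,4R)-4-(4-benzyloxy-3-methoxybenzyl)-3-[3,4-bis(benzyloxy)-5-methoxybenzylidene]dihydrofuran-2(3H)-one | COc1cc(C[C@H]2COC(=O)/C2=C\c2cc(OCc3ccccc3)c(OCc3ccccc3)c(OC)c2)ccc1OCc1ccccc1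
F4 | step 3 | 3-(4-benzyloxy-3-methoxyphenyl)propan-1-ol | COc1cc(CCCO)ccc1OCc1ccccc1
F5 | step 3 | 3-(4-benzyloxy-3-methoxyphenyl)propanal | COc1cc(CCC=O)ccc1OCc1ccccc1
F6 | step 3 | (S)-2-(4-benzyloxy-3-methoxybenzyl)-3-hydroxypropanal | O=C[C@H](CO)Cc1ccc(OCc2ccccc2)c(OC)c1
F7 | step 7 | (R)-tert-butyl{[2-(4-benzyloxy-3-methoxybenzyl)-4,4-dibromobut-3-en-1-yl]oxy}dimethylsilane | BrC(Br)=C[C@H](CO[Si](C)(C)C(C)(C)C)Cc1ccc(OCc2ccccc2)c(OC)c1
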